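The cyclohexane ring of the target is read as a reduced 4,4-dimethylcyclohex-2-enone: the carbinol carbon is a ketone, and the two adjacent ring CH2 groups between it and the CMe2 carbon are the CH=CH left by an aldol condensation. The ring is therefore assembled from three cheap pieces: isobutyraldehyde (CMe2 and its CH2), benzyl acetoacetate (the other CH2, the carbinol carbon and the methylidene-bearing carbon) and a silyloxyacetaldehyde (the stereogenic CH with its CH2 arm). Isobutyraldehyde adds in an asymmetric Michael reaction to the Knoevenagel adduct of the other two, and the 1,5-ketoaldehyde formed cyclises in the same pot. The ester later directs methylenation; luteolin is attached by Negishi coupling.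

Key step: step 2

The enantiomer of the amine–thiourea catalyst that gives the (R)-configured adduct 5 is used in step 2.

Step 1
Reactants: 1 2-[(tert-butyldimethylsilyl)oxy]acetaldehyde; 2 benzyl acetoacetate
Product: 3 benzyl 2-acetyl-4-[(tert-butyldimethylsilyl)oxy]but-2-enoate (E/Z mixture)
Conditions: piperidine (5 mol%), AcOH (5 mol%), 4 Å MS, CH2Cl2, 0 °C
Reagents that add atoms: none
Why: Knoevenagel condensation of the doubly activated methylene of 2 with the unhindered aldehyde 1; low temperature and sieves should limit bis-addition and deconjugation, no stereocentre is formed and the E/Z mixture is used as such.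

Step 2
Reactants: 3 benzyl 2-acetyl-4-[(tert-butyldimethylsilyl)oxy]but-2-enoate; 4 isobutyraldehyde
Product: 6 benzyl (6R)-6-{[(tert-butyldimethylsilyl)oxy]methyl}-5,5-dimethyl-2-oxocyclohex-3-ene-1-carboxylate, via ketoaldehyde 5 (not isolated)
Conditions: 4 (3 equiv), 1-(trans-2-aminocyclohexyl)-3-[3,5-bis(trifluoromethyl)phenyl]thiourea (15 mol%, enantiomer giving (3R)-5), PhCO2H (15 mol%), H2O (2 equiv), toluene, rt; excess 4 evaporated; then piperidine/AcOH (20 mol% each), 4 Å MS, toluene, 50 °C
Reagents that add atoms: none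
Why: The primary amine of the catalyst converts 4 into an enamine while the thiourea hydrogen-bonds the 1,3-dicarbonyl unit of 3, so that the Michael addition joins the CMe2 carbon to the β-carbon of 3 from one face and sets the ring stereocentre under catalyst control (the E and Z forms of 3 should equilibrate through reversible amine addition); hydrolysis releases ketoaldehyde 5. Piperidinium acetate then effects the intramolecular aldol condensation between the acetyl CH3 and the neopentyl CHO, a 6-(enolendo)-exo-trig closure that creates the bond between the two future ring CH2 carbons as a C=C and is made irreversible by dehydration. The closest known reaction type is the amine-catalysed Michael/aldol-condensation (Robinson-type) synthesis of cyclohexenones from acetoacetates and enals and from isobutyraldehyde and vinyl ketones, together with amine–thiourea-catalysed additions of α,α-disubstituted aldehydes to doubly activated alkenes. Regioselectivity is secured by the substrate: the aldehyde has no α-hydrogen, closure from the more acidic CH between the two carbonyl groups would give a cyclobutane and reverts, and only the methyl group reaches the aldehyde through a six-membered ring. The ester-bearing carbon stays epimerisable, which is of no consequence because it becomes sp2 in step 3.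

Step 3
Reactants: 6 benzyl (6R)-6-{[(tert-butyldimethylsilyl)oxy]methyl}-5,5-dimethyl-2-oxocyclohex-3-ene-1-carboxylate
Product: 8 (3S)-3-{[(tert-butyldimethylsilyl)oxy]methyl}-4,4-dimethyl-2-methylidenecyclohexan-1-one, via keto acid 7 (not isolated)
Conditions: H2 (1 atm), 10% Pd/C, EtOAc, rt; filter; then 37% aq. CH2O, Et2NH, THF, 0 °C to rt; NaOAc/AcOH, 50 °C; product used at once
Reagents that add atoms: formaldehyde, C=O
Why: Heterogeneous hydrogenation saturates the enone C=C and cleaves the benzyl ester, and the β-keto acid then undergoes decarboxylative Mannich methylenation (aminomethylation at the carbon between C=O and CO2H, then loss of CO2 and amine), which places the methylidene regiospecifically on the carbon that carried the carboxyl group without touching the stereocentre.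

Step 4
Reactants: 8 (3S)-3-{[(tert-butyldimethylsilyl)oxy]methyl}-4,4-dimethyl-2-methylidenecyclohexan-1-one
Product: 9 (1R,3S)-3-{[(tert-butyldimethylsilyl)oxy]methyl}-4,4-dimethyl-2-methylidenecyclohexan-1-ol (cis)
Conditions: NaBH4, CeCl3·7H2O, MeOH, −78 °C
Reagents that add atoms: none
Why: Luche 1,2-reduction; axial hydride delivery to the conformer with an equatorial CH2OTBS group and equatorial delivery to the conformer with an axial CH2OTBS group (which blocks the axial path) both lead to the cis alcohol, so the carbinol centre should be set (R) by substrate control.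

Step 5
Reactants: 9 (1R,3S)-3-{[(tert-butyldimethylsilyl)oxy]methyl}-4,4-dimethyl-2-methylidenecyclohexan-1-ol
Product: 10 (1S,3S)-3-{[(tert-butyldimethylsilyl)oxy]methyl}-4,4-dimethyl-2-methylidenecyclohexyl benzoate (trans)
Conditions: PPh3, DIAD, PhCO2H, toluene, 0 °C to rt
Reagents that add atoms: benzoic acid, O=C(O)c1ccccc1
Why: Mitsunobu esterification proceeds by SN2 displacement of the alkoxyphosphonium ion and therefore inverts the carbinol centre to (S), which gives the trans relationship required in the target and installs a base-labile protecting group at the same time.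

Step 6
Reactants: 10 (1S,3S)-3-{[(tert-butyldimethylsilyl)oxy]methyl}-4,4-dimethyl-2-methylidenecyclohexyl benzoate
Product: 11 (1S,3S)-3-(hydroxymethyl)-4,4-dimethyl-2-methylidenecyclohexyl benzoate
Conditions: HF·pyridine, pyridine, THF, 0 °C to rt
Reagents that add atoms: none
Why: Buffered fluoride desilylation cleaves the primary silyl ether and should leave the benzoate and the allylic system untouched.

Step 7
Reactants: 11 (1S,3S)-3-(hydroxymethyl)-4,4-dimethyl-2-methylidenecyclohexyl benzoate
Product: 12 (1S,3S)-3-(iodomethyl)-4,4-dimethyl-2-methylidenecyclohexyl benzoate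
Conditions: I2, PPh3, imidazole, CH2Cl2, 0 °C
Reagents that add atoms: iodine, II
Why: Garegg–Samuelsson (Appel-type) iodination converts the primary alcohol into the iodide by SN2 displacement of the alkoxyphosphonium ion; the stereocentres are not involved.

Step 8
Reactants: 13 luteolin
Product: 14 7-[(tert-butyldimethylsilyl)oxy]-2-{3,4-bis[(tert-butyldimethylsilyl)oxy]phenyl}-5-hydroxy-4H-chromen-4-one
Conditions: TBSCl (3.3 equiv), imidazole, DMF, 0 °C to rt
Reagents that add atoms: tert-butyldimethylsilyl chloride, C[Si](C)(Cl)C(C)(C)C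
Why: Phenol silylation; the 5-hydroxyl, hydrogen-bonded to the C4 carbonyl and peri-hindered, should remain free when the amount of reagent is controlled.

Step 9
Reactants: 14 7-[(tert-butyldimethylsilyl)oxy]-2-{3,4-bis[(tert-butyldimethylsilyl)oxy]phenyl}-5-hydroxy-4H-chromen-4-one
Product: 15 7-[(tert-butyldimethylsilyl)oxy]-2-{3,4-bis[(tert-butyldimethylsilyl)oxy]phenyl}-5-hydroxy-6-iodo-4H-chromen-4-one
Conditions: BnNMe3 ICl2 (1.05 equiv), CaCO3, CH2Cl2/MeOH, rt
Reagents that add atoms: benzyltrimethylammonium dichloroiodate, C[N+](C)(C)Cc1ccccc1.Cl[I-]Cl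
Why: Electrophilic aromatic iodination on ring A at C6, ortho to the free chelated 5-hydroxyl and between the two oxygen substituents, the regioselectivity known for 5-hydroxy-7-alkoxyflavones with this reagent; CaCO3 buffers the HCl and protects the silyl ethers.

Step 10
Reactants: 12 (1S,3S)-3-(iodomethyl)-4,4-dimethyl-2-methylidenecyclohexyl benzoate; 15 7-[(tert-butyldimethylsilyl)oxy]-2-{3,4-bis[(tert-butyldimethylsilyl)oxy]phenyl}-5-hydroxy-6-iodo-4H-chromen-4-one
Product: 17 (1S,3S)-3-({7-[(tert-butyldimethylsilyl)oxy]-2-{3,4-bis[(tert-butyldimethylsilyl)oxy]phenyl}-5-hydroxy-4-oxo-4H-chromen-6-yl}methyl)-4,4-dimethyl-2-methylidenecyclohexyl benzoate, via alkylzinc iodide 16 (not isolated)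
Conditions: 12, Zn dust (TMSCl-activated), LiCl, THF, 35 °C; then added slowly to 15 (1.2 equiv), Pd(OAc)2 (5 mol%), SPhos (10 mol%), THF, rt
Reagents that add atoms: none
Why: Zinc insertion into the primary C–I bond tolerates the ester, and Negishi cross-coupling joins the sp3 carbon to C6 of the flavone; oxidative addition to the aryl iodide, kept in excess by slow addition of the zinc reagent, should outpace ionisation of the hindered allylic benzoate, and a chelated phenol is tolerated by alkylzinc halides under these conditions.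

Step 11
Reactants: 17 (1S,3S)-3-({7-[(tert-butyldimethylsilyl)oxy]-2-{3,4-bis[(tert-butyldimethylsilyl)oxy]phenyl}-5-hydroxy-4-oxo-4H-chromen-6-yl}methyl)-4,4-dimethyl-2-methylidenecyclohexyl benzoate
Product: 18 target
Conditions: K2CO3, degassed MeOH, argon, rt; then AcOH
Reagents that add atoms: none
Why: Base-mediated methanolysis (transesterification of the benzoate, cleavage of the aryl silyl ethers) should free all five hydroxyl groups without acid, so the allylic alcohol and the exocyclic alkene are not endangered.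

Compound list
1 | 2-[(tert-butyldimethylsilyl)oxy]acetaldehyde | O=CCO[Si](C)(C)C(C)(C)C | starting material
2 | benzyl acetoacetate | CC(=O)CC(=O)OCc1ccccc1 | starting material
3 | benzyl 2-acetyl-4-[(tert-butyldimethylsilyl)oxy]but-2-enoate (E/Z mixture) | CC(=O)C(=CCO[Si](C)(C)C(C)(C)C)C(=O)OCc1ccccc1 | intermediate
4 | isobutyraldehyde | CC(C)C=O | starting material
5 | benzyl (3R)-2-acetyl-3-{[(tert-butyldimethylsilyl)oxy]methyl}-4,4-dimethyl-5-oxopentanoate (epimers at C2) | CC(=O)C(C(=O)OCc1ccccc1)[C@@H](CO[Si](C)(C)C(C)(C)C)C(C)(C)C=O | intermediate (not isolated)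
6 | benzyl (6R)-6-{[(tert-butyldimethylsilyl)oxy]methyl}-5,5-dimethyl-2-oxocyclohex-3-ene-1-carboxylate (epimers at C1) | O=C(OCc1ccccc1)C1[C@@H](CO[Si](C)(C)C(C)(C)C)C(C)(C)C=CC1=O | intermediate
7 | (2R)-2-{[(tert-butyldimethylsilyl)oxy]methyl}-3,3-dimethyl-6-oxocyclohexane-1-carboxylic acid (epimers at C1) | O=C(O)C1[C@@H](CO[Si](C)(C)C(C)(C)C)C(C)(C)CCC1=O | intermediate (not isolated)
8 | (3S)-3-{[(tert-butyldimethylsilyl)oxy]methyl}-4,4-dimethyl-2-methylidenecyclohexan-1-one | C=C1[C@@H](CO[Si](C)(C)C(C)(C)C)C(C)(C)CCC1=O | intermediate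
9 | (1R,3S)-3-{[(tert-butyldimethylsilyl)oxy]methyl}-4,4-dimethyl-2-methylidenecyclohexan-1-ol | C=C1[C@@H](CO[Si](C)(C)C(C)(C)C)C(C)(C)CC[C@H]1O | intermediate
10 | (1S,3S)-3-{[(tert-butyldimethylsilyl)oxy]methyl}-4,4-dimethyl-2-methylidenecyclohexyl benzoate | C=C1[C@@H](CO[Si](C)(C)C(C)(C)C)C(C)(C)CC[C@@H]1OC(=O)c1ccccc1 | intermediate
11 | (1S,3S)-3-(hydroxymethyl)-4,4-dimethyl-2-methylidenecyclohexyl benzoate | C=C1[C@@H](CO)C(C)(C)CC[C@@H]1OC(=O)c1ccccc1 | intermediate
12 | (1S,3S)-3-(iodomethyl)-4,4-dimethyl-2-methylidenecyclohexyl benzoate | C=C1[C@@H](CI)C(C)(C)CC[C@@H]1OC(=O)c1ccccc1 | intermediate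
13 | luteolin | O=c1cc(-c2ccc(O)c(O)c2)oc2cc(O)cc(O)c12 | starting material
14 | 7-[(tert-butyldimethylsilyl)oxy]-2-{3,4-bis[(tert-butyldimethylsilyl)oxy]phenyl}-5-hydroxy-4H-chromen-4-one | O=c1cc(-c2ccc(O[Si](C)(C)C(C)(C)C)c(O[Si](C)(C)C(C)(C)C)c2)oc2cc(O[Si](C)(C)C(C)(C)C)cc(O)c12 | intermediate
15 | 7-[(tert-butyldimethylsilyl)oxy]-2-{3,4-bis[(tert-butyldimethylsilyl)oxy]phenyl}-5-hydroxy-6-iodo-4H-chromen-4-one | O=c1cc(-c2ccc(O[Si](C)(C)C(C)(C)C)c(O[Si](C)(C)C(C)(C)C)c2)oc2cc(O[Si](C)(C)C(C)(C)C)c(I)c(O)c12 | intermediate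
16 | ({(1S,3S)-3-(benzoyloxy)-6,6-dimethyl-2-methylidenecyclohexyl}methyl)zinc iodide | C=C1[C@@H](C[Zn]I)C(C)(C)CC[C@@H]1OC(=O)c1ccccc1 | intermediate (not isolated)
17 | (1S,3S)-3-({7-[(tert-butyldimethylsilyl)oxy]-2-{3,4-bis[(tert-butyldimethylsilyl)oxy]phenyl}-5-hydroxy-4-oxo-4H-chromen-6-yl}methyl)-4,4-dimethyl-2-methylidenecyclohexyl benzoate | C=C1[C@@H](Cc2c(O[Si](C)(C)C(C)(C)C)cc3oc(-c4ccc(O[Si](C)(C)C(C)(C)C)c(O[Si](C)(C)C(C)(C)C)c4)cc(=O)c3c2O)C(C)(C)CC[C@@H]1OC(=O)c1ccccc1 | intermediate
18 | 2-(3,4-dihydroxyphenyl)-5,7-dihydroxy-6-{[(1S,3S)-3-hydroxy-6,6-dimethyl-2-methylidenecyclohexyl]methyl}-4H-chromen-4-one | C=C1[C@@H](Cc2c(O)cc3oc(-c4ccc(O)c(O)c4)cc(=O)c3c2O)C(C)(C)CC[C@@H]1O | target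

Total step count: 11. Longest linear sequence: 9 steps (steps 1 to 7, 10 and 11); steps 8 and 9 prepare the flavone partner.

Steps most likely to fail

Step 2. The enamine may add with poor facial discrimination, or the primary-amine catalyst may be sequestered as an enaminone of the β-keto ester so that turnover stops. The fallback sets out from 3 and comes back at 9. The annulation is run without a chiral catalyst (pyrrolidine/AcOH for both stages), which gives 6 as a racemate, that is, together with its enantiomer ent-6 F2, formed through the enantiomeric ketoaldehyde ent-5 F1. The racemate is taken through steps 3 and 4 unchanged, which also gives the enantiomeric keto acid ent-7 F3, the enone ent-8 F4 and the cis alcohol ent-9 F5. The racemic cis alcohol is resolved by lipase-catalysed acylation (lipase from Burkholderia cepacia, vinyl acetate, MTBE). By the Kazlauskas rule the (1R)-carbinol 9 should be acylated faster, to the acetate of 9 F6, while F5 stays behind. Chromatographic separation and methanolysis of F6 (K2CO3, MeOH) return 9.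

Step 5. Benzoate may attack the exocyclic methylidene carbon (SN2′) or the alkoxyphosphonium ion may eliminate instead of undergoing clean inversion; incomplete cis selectivity in step 4 would add to this. The fallback sets out from 8 and comes back at 12. The silyl ether of 8 is cleaved first (HF·pyridine) to the hydroxy enone F7. The free primary hydroxyl then directs the reduction: Me4NBH(OAc)3 in MeCN/AcOH at −20 °C binds the alkoxide and should deliver hydride within the complex to the carbonyl face syn to the CH2O arm, giving the trans diol F8 directly (this reagent does not reduce ketones that lack a bound hydroxyl). Selective iodination of the primary hydroxyl (I2, PPh3, imidazole, 0 °C) gives the iodo alcohol F9, and benzoylation (BzCl, pyridine, DMAP) returns 12.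

Step 10. Zerovalent palladium may ionise the allylic benzoate (π-allyl formation, then elimination or allylic alkylation), and coupling at the doubly ortho-substituted iodide may be slow enough for the zinc reagent to be lost by protonation or β-hydride elimination. The fallback sets out from 12 and comes back at 18. The benzoate is exchanged for a silyl ether before the coupling, so that no ionisable allylic ester meets the catalyst. Methanolysis of 12 (K2CO3, MeOH) gives the iodo alcohol F9 of the preceding fallback, and TBSOTf/2,6-lutidine gives the silyl ether F10. Zinc insertion gives the alkylzinc iodide F11, and Negishi coupling with 15 (Pd(OAc)2/CPhos, THF, 40 °C, which the silyl ether tolerates) gives the tetrasilyl compound F12. TBAF/AcOH in THF then removes all four silyl groups and gives 18.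

Further compounds
F1 | step 2 | benzyl (3S)-2-acetyl-3-{[(tert-butyldimethylsilyl)oxy]methyl}-4,4-dimethyl-5-oxopentanoate (ent-5) | CC(=O)C(C(=O)OCc1ccccc1)[C@H](CO[Si](C)(C)C(C)(C)C)C(C)(C)C=O
F2 | step 2 | benzyl (6S)-6-{[(tert-butyldimethylsilyl)oxy]methyl}-5,5-dimethyl-2-oxocyclohex-3-ene-1-carboxylate (ent-6) | O=C(OCc1ccccc1)C1[C@H](CO[Si](C)(C)C(C)(C)C)C(C)(C)C=CC1=O
F3 | step 2 | (2S)-2-{[(tert-butyldimethylsilyl)oxy]methyl}-3,3-dimethyl-6-oxocyclohexane-1-carboxylic acid (ent-7) | O=C(O)C1[C@H](CO[Si](C)(C)C(C)(C)C)C(C)(C)CCC1=O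
F4 | step 2 | (3R)-3-{[(tert-butyldimethylsilyl)oxy]methyl}-4,4-dimethyl-2-methylidenecyclohexan-1-one (ent-8) | C=C1[C@H](CO[Si](C)(C)C(C)(C)C)C(C)(C)CCC1=O
F5 | step 2 | (1S,3R)-3-{[(tert-butyldimethylsilyl)oxy]methyl}-4,4-dimethyl-2-methylidenecyclohexan-1-ol (ent-9) | C=C1[C@H](CO[Si](C)(C)C(C)(C)C)C(C)(C)CC[C@@H]1O
F6 | step 2 | (1R,3S)-3-{[(tert-butyldimethylsilyl)oxy]methyl}-4,4-dimethyl-2-methylidenecyclohexyl acetate (acetate of 9) | C=C1[C@@H](CO[Si](C)(C)C(C)(C)C)C(C)(C)CC[C@H]1OC(C)=O
F7 | step 5 | (3S)-3-(hydroxymethyl)-4,4-dimethyl-2-methylidenecyclohexan-1-one | C=C1[C@@H](CO)C(C)(C)CCC1=O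
F8 | step 5 | (1S,3S)-3-(hydroxymethyl)-4,4-dimethyl-2-methylidenecyclohexan-1-ol | C=C1[C@@H](CO)C(C)(C)CC[C@@H]1O
F9 | step 5 | (1S,3S)-3-(iodomethyl)-4,4-dimethyl-2-methylidenecyclohexan-1-ol | C=C1[C@@H](CI)C(C)(C)CC[C@@H]1O
F10 | step 10 | tert-butyl{[(1S,3S)-3-(iodomethyl)-4,4-dimethyl-2-methylidenecyclohexyl]oxy}dimethylsilane | C=C1[C@@H](CI)C(C)(C)CC[C@@H]1O[Si](C)(C)C(C)(C)C
F11 | step 10 | ({(1S,3S)-3-[(tert-butyldimethylsilyl)oxy]-6,6-dimethyl-2-methylidenecyclohexyl}methyl)zinc iodide | C=C1[C@@H](C[Zn]I)C(C)(C)CC[C@@H]1O[Si](C)(C)C(C)(C)C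
F12 | step 10 | 7-[(tert-butyldimethylsilyl)oxy]-2-{3,4-bis[(tert-butyldimethylsilyl)oxy]phenyl}-6-({(1S,3S)-3-[(tert-butyldimethylsilyl)oxy]-6,6-dimethyl-2-methylidenecyclohexyl}methyl)-5-hydroxy-4H-chromen-4-one | C=C1[C@@H](Cc2c(O[Si](C)(C)C(C)(C)C)cc3oc(-c4ccc(O[Si](C)(C)C(C)(C)C)c(O[Si](C)(C)C(C)(C)C)c4)cc(=O)c3c2O)C(C)(C)CC[C@@H]1O[Si](C)(C)C(C)(C)C
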